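If the reagent in the larch flask went wholly onto triple product, at 3 reagent per substrate, how far would the charge reach? That question opened the short meeting about this flask.

all flasks: substrate 0.050 M
- larch: reagent 0.10 M; capture agent 0.015 M; temperature 5 °C; the very flask that is asked about, followed so far
- oak: reagent 0.10 M; capture agent 0.015 M; temperature −10 °C; run made earlier
- flask: reagent 0.100 M; capture agent 0.0150 M; temperature 5 °C; time 3.0 h

| run | time / min | triple product / % | substrate / % |
|---|---|---|---|
| larch | 10.0 | 6 | 61 |
| larch | 30.0 | 24 | 31 |
| larch | 50.0 | 38 | 23 |
| larch | 80.0 | 45 | 16 |
| larch | 120 | 50 | 14 |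
| larch | 150 | 48 | 13 |
| larch | 180 | 54 | 16 |
| oak | 20.0 | 4 | 67 |
| oak | 60.0 | 13 | 45 |
| oak | 120 | 27 | 28 |
| oak | 180 | 36 | 25 |
| oak | 240 | 41 | 21 |
| oak | 300 | 49 | 19 |
| oak | 360 | 49 | 21 |

(standard deviation of a reading: 2 percentage points)

- blue: at 3.0 h raise the temperature by 15 K, then wait 6.0 h
- green: change nothing and wait 6.0 h more
- grey: at 3.0 h add reagent, 50.0 % of the amount charged, then wait 6.0 h
- red: at 3.0 h take out 90 % of the triple product then present, then wait 6.0 h

- removed triple product is counted in
- additions bring no volume worth counting

- triple product, in percent of the substrate first charged, at 3.0 h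
- which option adds most triple product ("none" when 2 percentage points or less is all one gets) (blue / green / grey / red / none)
- triple product present, with what was taken out counted in, in percent of the substrate first charged, after green
- triple product present, with what was taken out counted in, in percent of the substrate first charged, after red

The chair proposed this clean case as the zero of the scale and named it the reagent ceiling: reagent charged over 3 times substrate charged, here 66.7 %.

The analyst reported that larch stood at 50 % triple product and 14 % substrate at 120 min, and put the plateau, averaged from that reading on, at 50.7 %. By the analyst's reckoning, the triple product at 120 min had cost 75.0 % of the reagent charge. A further 36.0 % of the substrate stood in neither column. If that material carried one or two reagent each, it held 18.0 % to 36.0 % of the charge, against the 25.0 % still unaccounted for. So the larch readings, with their scatter, allow reagent to be the limiting reagent.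

A colleague added that the colder oak run had read 49 % triple product at 360 min. The chair then noted that grey lifts the ceiling to 100 %, while blue, green and red add no reagent and leave it where it stands.

The forecaster, judging that “this looks like a stopped reaction rather than a slow one”, gave 51 % at 3.0 h (range 48 % to 54 %), 52 % after green (49 % to 57 %), 52 % after red (49 % to 60 %), and named grey as best.

The simulation of the larch flask, run on the scheme below, gave 50.1 % at 3.0 h.

    substrate + reagent → mono adduct + released group (k = 0.0110 L mol⁻¹ s⁻¹, Ea = 53.0 kJ mol⁻¹)
    mono adduct → side product (k = 1.20 × 10⁻⁴ s⁻¹, Ea = 82.0 kJ mol⁻¹)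
    reagent + double product → triple product + released group (k = 0.0220 L mol⁻¹ s⁻¹, Ea = 45.0 kJ mol⁻¹)
    mono adduct + capture agent → trapped intermediate (k = 0.00570 L mol⁻¹ s⁻¹, Ea = 53.0 kJ mol⁻¹)
    reagent + mono adduct → double product + released group (k = 0.0230 L mol⁻¹ s⁻¹, Ea = 57.0 kJ mol⁻¹)
    (constants at 5 °C)

That lies inside the forecast's range and under the ceiling of 66.7 %, with 1.37 % of the reagent charge free at 180 min. Grey added 26 percentage points, against 1.5 points for green, 1.5 points for red and 1.4 points for blue; green ended at 51.6 % and red at 51.6 %. The main reason the larch flask holds no more triple product at 3.0 h is the using up of reagent: the same run with reagent kept from being used up reaches 92.0 % instead of 50.1 %. The neighbour flask with 0.20 M of substrate has a ceiling of 16.7 % and holds 3.15 % triple product at 180 min.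

(The runs are simulated for an exercise; scatter was added.)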